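Per second, each G in this flask has 4 ways out, and this note for whoever takes over the bench rests on how they divide.

Z 0.19 M; G 0.800 equiv (in portions, 3); L 0.0950 M; time 30 min; the portions of G follow each other after 12 s, the first at the start

    2 G → G2 (k1 = 0.59 M⁻¹ s⁻¹)
    Z + 2 G → J (k2 = 2.1 M⁻² s⁻¹)
    Z + Z.G → Z.Z.G (k3 = 2.3 M⁻¹ s⁻¹)
    G + L → G.L (k4 = 1.3 M⁻¹ s⁻¹)
    Z + G → Z.G (k5 = 0.43 M⁻¹ s⁻¹)

- in percentages every species weighs as the Z in it: one Z.Z.G counts as two
- a doubled species enters its step squared and goes two at a time
- the reaction counts as stopped when no species that holds the Z changes by six tenths of a point or more over the second half of the time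
- run time (flask): 30 min

- at 30 min, what has stopped the reaction, if anything has (all of Z has reacted / G has run out first / forward and back rates have come level / it is still moving)
- how much of the Z has reacted by 30 min
- how much Z.Z.G there is at 30 min, in percent of the Z charged

The flask holds Z, L and the first portion of G, with further portions following. The charged G is 0.152 M. Each Z.Z.G holds two Z to one G, so turning the 0.19 M of Z into Z.Z.G takes 0.0950 M of G, and the charge is more than that. But L also takes G, and so do G2 and J, so I write the balance of G to see whether G or Z gives out first. The half-life of G by its step with L alone, with L as charged, is 0.094 min, far shorter than the 30 min, so I expect a quiet flask when you come.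

G falls from a full portion towards nothing, so I hold [G] at half a portion, and [Z] and [L] at their charges:

[G] = 0.0253 M
into G.L: 1.3 M⁻¹ s⁻¹ × 0.0950 M = 0.124 s⁻¹
into Z.G: 0.43 M⁻¹ s⁻¹ × 0.19 M = 0.0817 s⁻¹
into G2: 2 × 0.59 M⁻¹ s⁻¹ × 0.0253 M = 0.0299 s⁻¹
into J: 2 × 2.1 M⁻² s⁻¹ × 0.19 M × 0.0253 M = 0.0202 s⁻¹

The share of G that reaches Z as Z.G is the second line over the sum, 32.0%. Each Z.G then takes a second Z, so:

Z.Z.G = 2 × 32.0% × 0.800 = 51.2%
conversion = 51.2% + 3.17% from J = 54.4%

That leaves Z over, so by this reckoning, with its side losses counted, G is the limiting reagent of this flask. Do not add L, because it pulls on G harder than Z does, and a G taken by L makes no Z.Z.G.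

The forecast gives G has run out first, 56% and 53%, starting from “G lasts only seconds per portion”.

The simulation gives G has run out first, 55.4% reacted and 52.0% Z.Z.G. In this flask G went to G.L and Z.G during the additions, with Z.G passing on to Z.Z.G close behind: at 0.400 min Z.Z.G stood at 29.7% and Z.G at 1.15%. By 15.0 min G stood at 0%, and Z stayed at 44.6% through 30.0 min. The Z.Z.G found means a share of 32.5%, against my 32.0%. For the flask with 0.47 M of Z and the same [L], half a portion is 0.0627 M, so the share is 38.6% and the reckoned Z.Z.G 61.8%; that flask holds 62.1%.

(The rate constants are invented; the rest is arithmetic.)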